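Slowness is what I weigh first in this flask, where second end groups are fed over 4.0 h into first end groups and protic impurity, and the run lasts 6.0 d.

first end groups 0.10 M; second end groups 1.10 equiv (fed, over 4.0 h); protic impurity 0.0300 M; time 6.0 d

    first end groups + second end groups → links (k1 = 0.0226 L mol⁻¹ min⁻¹)
    first end groups + second end groups → rings, rate k2*[first end groups] as long as [second end groups] is above zero (k2 = 1.38 × 10⁻⁴ min⁻¹)
    second end groups + protic impurity → quenched reagent (k3 = 0.468 L mol⁻¹ min⁻¹)
    links ⇌ isomer of the product (K4 = 0.17, k4 = 0.00167 min⁻¹)

1. links at 6.0 d, in percent of the first end groups charged
2. rings at 6.0 d, in percent of the first end groups charged

Who takes the fed reagent first? At the charged amounts, the claim of the protic impurity is 6.21 times that of the first end groups, so I take its charge off first. I carry 0.0800 M of spare reagent, the second end groups charged minus the protic impurity charged. This is less than the 0.10 M of first end groups, so second end groups are the limiting reagent, and 0.0200 M of first end groups should stay over.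

Is there time? Against that remnant, the lifetime of second end groups is about 1.54 d, which is shorter than the run, so I let the spare reagent be consumed.

How does it divide? Links and rings each cost one second end group, and links outrun rings while [second end groups] stands above the balance k2/k1, 0.00611 M. Taking the spare reagent as present at once, integration gives rings as the balance times the logarithm of one plus spare over balance: 16.2%. Links and isomer have a relaxation half-life of 1.01 h, short against the run, so the rest splits between them at the equilibrium constant 0.17, giving 54.6% links.

The forecast says 53% links and 18% rings: "Impurity is fast but not instantaneous". Its rings are more than mine, its links fewer.

The flask gives 53.2% links and 17.8% rings, as the forecast said. At 6.00 d it holds 20.0% of first end groups, and the spare reagent leaves 20.0%.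

In the neighbour flask with 0.075 M of protic impurity, the spare reagent is 0.0350 M, so I expect 65.0% of first end groups left and 11.6% rings. That flask ends with 64.8% of first end groups and 12.3% rings.

The numbers of this flask are assumed; the result is computed.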